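**Strategy.** The route rests on cutting the unfunctionalised CH2–CH2 bond C9'–C10' of the hexadecyl chain (C1' sits on ring carbon C3 of the furan-2,5-dione, C15' is the acetoxy stereocentre). C9' is the ninth methylene from the ring and C10' the fifth from the stereocentre, so both are unactivated primary carbons far from either functional end. One pot forges the bond by an sp3–sp3 B-alkyl Suzuki coupling: 9-BBN hydroboration of a terminal alkene puts boron on C9', and Pd/PCy3 joins it to a primary bromide at C10'. The precursors are di-tert-butyl 2-methyl-3-(non-8-enyl)maleate, a masked anhydride ring made by three-component carbocupration–methylation, and (S)-7-bromoheptan-2-yl acetate from (S)-propylene oxide. TFA finally closes the ring.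

Key step: step 4

Remark: the side chain is numbered C1' (on ring carbon C3) to C16' (terminal CH3); the stereodescriptor in the target SMILES corresponds to (S) at C15'. But-3-enylmagnesium bromide is taken as the commercial THF solution.

**Step 1**
Reactants: 1 (S)-propylene oxide; 2 but-3-en-1-ylmagnesium bromide
Product: 4 (S)-hept-6-en-2-yl acetate, via magnesium alkoxide 3 (not isolated)
Conditions: CuI (10 mol%), THF, −30 → 0 °C; then Ac2O, DMAP (cat.), 0 °C → rt
Reagents that add atoms: acetic anhydride, CC(=O)OC(C)=O
Why: Copper-catalysed SN2 opening of a terminal epoxide by a Grignard reagent occurs at the unsubstituted CH2, so the C–O stereocentre of 1 is carried over unchanged as (S), and the magnesium alkoxide is then O-acetylated in the same flask (DMAP-catalysed acylation).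

**Step 2**
Reactants: 4 (S)-hept-6-en-2-yl acetate
Product: 5 (S)-7-bromoheptan-2-yl acetate
Conditions: HBr (g), (PhCO2)2 (cat.), hexane, 0 °C
Reagents that add atoms: hydrogen bromide, Br
Why: Peroxide-initiated radical-chain (Kharasch) hydrobromination adds the bromine atom to the terminal carbon via the secondary radical, giving the anti-Markovnikov primary bromide without involving the acetate or the remote stereocentre.

**Step 3**
Reactants: 6 9-bromonon-1-ene; 7 di-tert-butyl but-2-ynedioate
Product: 11 di-tert-butyl (2Z)-2-methyl-3-(non-8-en-1-yl)but-2-enedioate, via Grignard reagent 8 (not isolated), via alkylcopper reagent 9 (not isolated), via alkenylcopper adduct 10 (not isolated)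
Conditions: Mg, THF, rt; CuBr·SMe2 (1 equiv), THF, −40 °C; 7, −78 °C; then MeI, HMPA, −78 °C → rt
Reagents that add atoms: iodomethane, CI
Why: Three-component carbocupration–alkylation of an alkynedioate, in which the alkylcopper adds syn across the triple bond at −78 °C and the resulting alkenylcopper is C-methylated with retention, so the two esters should end up cis (Z).

**Step 4**
Reactants: 11 di-tert-butyl (2Z)-2-methyl-3-(non-8-en-1-yl)but-2-enedioate; 5 (S)-7-bromoheptan-2-yl acetate
Product: 13 di-tert-butyl (2Z)-2-[(15S)-15-acetoxyhexadecyl]-3-methylbut-2-enedioate, via alkyl-9-BBN borane 12 (not isolated)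
Conditions: 11 (1.3 equiv), 9-BBN (1.25 equiv), THF, rt; then 5 (1.0 equiv), Pd(OAc)2 (4 mol%), PCy3 (8 mol%), K3PO4·H2O (1.2 equiv), THF, rt
Reagents that add atoms: none
Why: 9-BBN adds anti-Markovnikov to the monosubstituted alkene of 11 and places boron on terminal C9'; the base-activated borate then transmetalates to the alkylpalladium(II) bromide formed by SN2-type oxidative addition of primary bromide 5 to Pd(0)/PCy3, and reductive elimination forms the C9'–C10' CH2–CH2 bond. The closest known reaction type is the room-temperature B-alkyl Suzuki–Miyaura coupling of unactivated primary alkyl bromides bearing β-hydrogens with alkyl-9-BBN reagents. No ring is closed and no stereocentre is created; the (S) centre of 5 lies five carbons from the reacting carbon and is carried through unchanged. The hydroboration must be chemoselective, and the substrate secures this: the maleate C=C is tetrasubstituted, electron-poor and flanked by tert-butyl esters, so only the terminal alkene reacts, and the slight excess of 11 over 9-BBN leaves no B–H to meet the acetate of 5. Cross-coupling must outrun β-hydride elimination, which the bulky electron-rich PCy3 ligand secures, and the acetate and tert-butyl esters should tolerate K3PO4·H2O at room temperature.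

**Step 5**
Reactants: 13 di-tert-butyl (2Z)-2-[(15S)-15-acetoxyhexadecyl]-3-methylbut-2-enedioate
Product: 15 (2S)-16-(4-methyl-2,5-dioxo-2,5-dihydrofuran-3-yl)hexadecan-2-yl acetate (target), via maleic diacid 14 (not isolated)
Conditions: TFA/CH2Cl2 (1:1), rt; concentrate from toluene
Reagents that add atoms: none
Why: Acidolysis of both tert-butyl esters (loss of isobutene) leaves the secondary acetate and its stereocentre untouched, and the cis-dialkylmaleic acid should cyclodehydrate spontaneously to the five-membered anhydride under the acidic conditions.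

**Compound list**
1 | (S)-propylene oxide [(2S)-2-methyloxirane] | C[C@H]1CO1 | starting material
2 | but-3-en-1-ylmagnesium bromide (THF solution) | C=CCC[Mg]Br | starting material
3 | bromomagnesium (2S)-hept-6-en-2-olate | C[C@H](O[Mg]Br)CCCC=C | intermediate (not isolated)
4 | (S)-hept-6-en-2-yl acetate | CC(=O)O[C@@H](C)CCCC=C | intermediate
5 | (S)-7-bromoheptan-2-yl acetate | CC(=O)O[C@@H](C)CCCCCBr | intermediate
6 | 9-bromonon-1-ene | C=CCCCCCCCBr | starting material
7 | di-tert-butyl but-2-ynedioate (di-tert-butyl acetylenedicarboxylate) | CC(C)(C)OC(=O)C#CC(=O)OC(C)(C)C | starting material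
8 | non-8-en-1-ylmagnesium bromide | C=CCCCCCCC[Mg]Br | intermediate (not isolated)
9 | non-8-en-1-ylcopper (Me2S/MgBr2 complex) | C=CCCCCCCC[Cu] | intermediate (not isolated)
10 | di-tert-butyl 2-cuprio-3-(non-8-en-1-yl)but-2-enedioate (esters cis, Cu cis to the chain) | CC(C)(C)OC(=O)/C([Cu])=C(/CCCCCCCC=C)C(=O)OC(C)(C)C | intermediate (not isolated)
11 | di-tert-butyl (2Z)-2-methyl-3-(non-8-en-1-yl)but-2-enedioate | CC(C)(C)OC(=O)/C(C)=C(/CCCCCCCC=C)C(=O)OC(C)(C)C | intermediate
12 | di-tert-butyl (2Z)-2-[9-(9-borabicyclo[3.3.1]nonan-9-yl)nonyl]-3-methylbut-2-enedioate | CC(C)(C)OC(=O)/C(C)=C(/CCCCCCCCCB1C2CCCC1CCC2)C(=O)OC(C)(C)C | intermediate (not isolated)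
13 | di-tert-butyl (2Z)-2-[(15S)-15-acetoxyhexadecyl]-3-methylbut-2-enedioate | CC(=O)O[C@@H](C)CCCCCCCCCCCCCC/C(C(=O)OC(C)(C)C)=C(\C)C(=O)OC(C)(C)C | intermediate
14 | (2Z)-2-[(15S)-15-acetoxyhexadecyl]-3-methylbut-2-enedioic acid | CC(=O)O[C@@H](C)CCCCCCCCCCCCCC/C(C(=O)O)=C(\C)C(=O)O | intermediate (not isolated)
15 | (2S)-16-(4-methyl-2,5-dioxo-2,5-dihydrofuran-3-yl)hexadecan-2-yl acetate | CC(=O)O[C@@H](C)CCCCCCCCCCCCCCC1=C(C)C(=O)OC1=O | target

**Totals.** Total step count: 5. Longest linear sequence: 4 steps (steps 1, 2, 4, 5).

**Steps most likely to fail**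

Step 4 (key step). Transmetalation of the alkylborate may be slow, so that β-hydride elimination or protodehalogenation of the alkylpalladium intermediate consumes the bromide. The fallback forms the same C9'–C10' bond by Wittig olefination and reduction; it sets out from 11 and 5 and comes back at 13. Hydroboration–oxidation of 11 (9-BBN, THF; then NaBO3·4H2O) should give di-tert-butyl (2Z)-2-(9-hydroxynonyl)-3-methylbut-2-enedioate F1. Dess–Martin oxidation should give di-tert-butyl (2Z)-2-methyl-3-(9-oxononyl)but-2-enedioate F2. Heating 5 with PPh3 in MeCN should give [(6S)-6-acetoxyheptyl]triphenylphosphonium bromide F3. The ylide of F3 (NaHMDS, 1 equiv, THF, −78 °C) and F2 should give di-tert-butyl (2Z)-2-[(9Z,15S)-15-acetoxyhexadec-9-en-1-yl]-3-methylbut-2-enedioate F4, whose chain alkene geometry is irrelevant. Its disubstituted alkene would be hydrogenated selectively over the tetrasubstituted maleate (H2, RhCl(PPh3)3, benzene/EtOH) to reach 13.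

Step 3. C-methylation of the ester-stabilised alkenylcopper may be sluggish, allowing protonation on work-up or Z-to-E isomerisation through the copper allenoate on warming. The fallback sets out from 6 and 7 (through alkenylcopper 10 generated as in step 3) and comes back at 11. The cold alkenylcopper would be quenched with I2 at −78 °C to give di-tert-butyl (2E)-2-iodo-3-(non-8-en-1-yl)but-2-enedioate F5 (esters cis). Its methyl group would then be introduced by Negishi coupling (MeZnCl, Pd(PPh3)4, THF, rt) to give 11.

Step 2. Ionic Markovnikov addition of HBr may compete with the radical chain, or the acetate may suffer acidolysis. The fallback sets out from 4 and comes back at 5. Hydroboration–oxidation (9-BBN, THF; then NaBO3·4H2O) should give (S)-7-hydroxyheptan-2-yl acetate F6, which an Appel reaction (CBr4, PPh3, CH2Cl2, 0 °C) would convert into 5.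

**Further compounds**
F1 | step 4 | di-tert-butyl (2Z)-2-(9-hydroxynonyl)-3-methylbut-2-enedioate | CC(C)(C)OC(=O)/C(C)=C(/CCCCCCCCCO)C(=O)OC(C)(C)C
F2 | step 4 | di-tert-butyl (2Z)-2-methyl-3-(9-oxononyl)but-2-enedioate | CC(C)(C)OC(=O)/C(C)=C(/CCCCCCCCC=O)C(=O)OC(C)(C)C
F3 | step 4 | [(6S)-6-acetoxyheptyl]triphenylphosphonium bromide | CC(=O)O[C@@H](C)CCCCC[P+](c1ccccc1)(c1ccccc1)c1ccccc1.[Br-]
F4 | step 4 | di-tert-butyl (2Z)-2-[(9Z,15S)-15-acetoxyhexadec-9-en-1-yl]-3-methylbut-2-enedioate | CC(=O)O[C@@H](C)CCCC/C=C\CCCCCCCC/C(C(=O)OC(C)(C)C)=C(\C)C(=O)OC(C)(C)C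
F5 | step 3 | di-tert-butyl (2E)-2-iodo-3-(non-8-en-1-yl)but-2-enedioate | CC(C)(C)OC(=O)/C(I)=C(/CCCCCCCC=C)C(=O)OC(C)(C)C
F6 | step 2 | (S)-7-hydroxyheptan-2-yl acetate | CC(=O)O[C@@H](C)CCCCCO
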